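**Retrosynthetic overview**

1. Side chain: disconnect the C4′=C5′ alkene (cross-metathesis, last step) to the core (2E)-penta-2,4-dienoate and (2S,3S)-3-methylpent-4-en-2-ol, the latter from trans-2,3-epoxybutane and a vinyl Grignard reagent.
2. Core (eremophilane-type numbering: C-1=C-2, C-3 acyloxy, C-4 methyl, C-5 angular methyl, C-7 hydroxyl, C-8 ketone, C-9=C-10): 7-OH by Rubottom oxidation, C-1=C-2 by dienol-ether dehydrogenation, ester by acylation of the 3β-alcohol, which comes from hydride reduction of the 3,8-dione.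
3. Key disconnection: the C-4–C-5 bond of the 3,8-dione, made by a one-carbon ring expansion (1,2-shift of the quaternary carbon onto a vinyl group activated by hydrogen-atom transfer) of the 1-vinyl carbinol silyl ether of the Hajos–Parrish ketone; this builds ring A and sets C-4.
4. Hajos–Parrish ketone from 2-methylcyclopentane-1,3-dione and methyl vinyl ketone by proline-catalysed aldol cyclisation, which sets C-5.
5. Ring order: the five-membered ring is bought, ring B (cyclohexenone) is closed by aldol condensation, and ring A arises last by enlarging the five-membered ring to six.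

Assumption: (2S,3S)-2,3-dimethyloxirane and (2E)-penta-2,4-dienoic acid are taken as catalogue chemicals.

**Route**

Step 1
Reactants: 1 2-methylcyclopentane-1,3-dione; 2 methyl vinyl ketone (but-3-en-2-one)
Product: 3 2-methyl-2-(3-oxobutyl)cyclopentane-1,3-dione
Conditions: H2O, 20 °C, 5 d
Reagents that add atoms: none
Why: Michael addition of the enolised 1,3-dione to the enone in water gives the C-alkylated triketone cleanly; no stereocentre is formed.

Step 2
Reactants: 3 2-methyl-2-(3-oxobutyl)cyclopentane-1,3-dione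
Product: 5 (S)-7a-methyl-2,3,7,7a-tetrahydro-1H-indene-1,5(6H)-dione (Hajos–Parrish ketone), via ketol 4 (not isolated)
Conditions: (S)-proline (3 mol%), DMF, 20 °C, 24 h; then H2SO4 (cat.), DMF, 95 °C, 3 h; recrystallisation
Reagents that add atoms: none
Why: Hajos–Parrish intramolecular aldol reaction, in which the (S)-proline enamine of the side-chain ketone attacks one of the two enantiotopic ring carbonyls through a hydrogen-bonded chair transition state and so sets the quaternary centre as S (about 93% ee, raised by recrystallisation), followed by acid dehydration of the ketol to the enone.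

Step 3
Reactants: 5 (S)-7a-methyl-2,3,7,7a-tetrahydro-1H-indene-1,5(6H)-dione; 6 vinylmagnesium bromide
Product: 8 (1R,7aS)-7a-methyl-1-[(trimethylsilyl)oxy]-1-vinyl-1,2,3,6,7,7a-hexahydro-5H-inden-5-one, via bromomagnesium alkoxide 7 (not isolated)
Conditions: CH2=CHMgBr (1.2 equiv), LaCl3·2LiCl (0.3 equiv), THF, −78 °C; then Me3SiCl (2 equiv), imidazole (2 equiv), −78 → 20 °C
Reagents that add atoms: chlorotrimethylsilane, C[Si](C)(C)Cl
Why: Grignard 1,2-addition goes to the saturated cyclopentanone, which is more electrophilic than the conjugated enone carbonyl (the same order as in the known selective NaBH4 reduction of this diketone), from the face anti to the angular methyl to give the 1R carbinol, whose alkoxide is silylated in the flask; this stereocentre is consumed in step 4.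

Step 4
Reactants: 8 (1R,7aS)-7a-methyl-1-[(trimethylsilyl)oxy]-1-vinyl-1,2,3,6,7,7a-hexahydro-5H-inden-5-one
Product: 9 (4aR,5R)-4a,5-dimethyl-4,4a,7,8-tetrahydronaphthalene-2,6(3H,5H)-dione
Conditions: [N,N′-bis(3,5-di-tert-butylsalicylidene)ethane-1,2-diaminato]cobalt (divalent cobalt, 5 mol%), N-fluoro-2,4,6-trimethylpyridinium triflate (1.3 equiv), PhSiH3 (1.2 equiv), acetone, 0 → 20 °C; then H2O
Reagents that add atoms: none
Why: Proposed new method: hydrogen-atom transfer from a trivalent cobalt hydride to the terminal vinyl carbon gives a secondary radical that is captured by divalent cobalt and oxidised to a tetravalent alkylcobalt species, whose C–Co bond is displaced with inversion by the antiperiplanar bond to the quaternary carbon (which migrates with retention and in preference to the CH2 carbon because it carries positive charge better) while the silyloxy oxygen pushes to the ketone and loses its silyl group, the silyl ether blocking the competing epoxide closure; the new methyl takes the exo position of the bridged transition state, syn to the angular methyl and away from the ring being enlarged, so the cis-dimethyl epimer (5R) is expected as the major product and is not epimerised under these neutral conditions; the closest known chemistry is the cobalt-salen radical–polar crossover semipinacol rearrangement of tertiary allylic alcohols with 1,1-disubstituted alkenes and strained or aryl migrating groups, together with Markovnikov hydrofunctionalisation of monosubstituted alkenes by the same catalyst system, neither shown for a vinyl carbinol ether with an unstrained cyclopentane-to-cyclohexanone expansion.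

Step 5
Reactants: 9 (4aR,5R)-4a,5-dimethyl-4,4a,7,8-tetrahydronaphthalene-2,6(3H,5H)-dione
Product: 10 (4aR,5R,6S)-6-hydroxy-4a,5-dimethyl-4,4a,5,6,7,8-hexahydronaphthalen-2(3H)-one
Conditions: K[HB(s-Bu)3] (1.1 equiv), THF, −78 → −40 °C; then aq. NH4Cl
Reagents that add atoms: none
Why: Bulky borohydride reduction, in which hydride reaches the saturated ketone (the β,β-disubstituted enone is inert at this temperature) along the equatorial α trajectory because the axial face is blocked by the syn-axial angular methyl, giving the axial 3β (6S) alcohol cis to both methyl groups.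

Step 6
Reactants: 10 (4aR,5R,6S)-6-hydroxy-4a,5-dimethyl-4,4a,5,6,7,8-hexahydronaphthalen-2(3H)-one; 11 (2E)-penta-2,4-dienoic acid
Product: 13 (1R,2S,8aR)-1,8a-dimethyl-6-oxo-1,2,3,4,6,7,8,8a-octahydronaphthalen-2-yl (2E)-penta-2,4-dienoate, via mixed anhydride 12 (not isolated)
Conditions: 11 (1.5 equiv), 2,4,6-Cl3C6H2COCl, Et3N, THF, 0 °C; then 10, DMAP, toluene, 20 °C (trace BHT)
Reagents that add atoms: none
Why: Yamaguchi esterification through the mixed anhydride acylates the hindered axial alcohol with retention at C-3, and the acid has no sp3 γ-hydrogen, so DMAP cannot deconjugate it.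

Step 7
Reactants: 13 (1R,2S,8aR)-1,8a-dimethyl-6-oxo-1,2,3,4,6,7,8,8a-octahydronaphthalen-2-yl (2E)-penta-2,4-dienoate
Product: 15 (1R,2S,8aR)-1,8a-dimethyl-6-oxo-1,2,6,7,8,8a-hexahydronaphthalen-2-yl (2E)-penta-2,4-dienoate, via TBS dienol ether 14 (not isolated)
Conditions: t-BuMe2SiOTf (1.3 equiv), Et3N (2 equiv), CH2Cl2, 0 °C; aq. NaHCO3 wash; then DDQ (1.05 equiv), CH2Cl2, 0 °C; then H2O
Reagents that add atoms: none
Why: Soft enolisation removes a γ-hydrogen at C-1 to give the extended silyl dienol ether, and DDQ then abstracts hydride from allylic C-2 (the classical dienol-ether dehydrogenation of steroid enones to linear dienones) to give the 1,9-dien-8-one without touching a stereocentre.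

Step 8
Reactants: 15 (1R,2S,8aR)-1,8a-dimethyl-6-oxo-1,2,6,7,8,8a-hexahydronaphthalen-2-yl (2E)-penta-2,4-dienoate
Product: 18 (1R,2S,7R,8aR)-7-hydroxy-1,8a-dimethyl-6-oxo-1,2,6,7,8,8a-hexahydronaphthalen-2-yl (2E)-penta-2,4-dienoate, via TMS enol ether 16 (not isolated), via silyloxy ketone 17 (not isolated)
Conditions: Me3SiOTf (1.3 equiv), Et3N (2 equiv), CH2Cl2, 0 °C; aq. NaHCO3 wash; then mCPBA (1.1 equiv), hexane/CH2Cl2, −20 °C; then aq. citric acid, THF, 20 °C
Reagents that add atoms: mCPBA (3-chloroperoxybenzoic acid), OOC(=O)c1cccc(Cl)c1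
Why: Rubottom oxidation, in which the dienone (no removable γ-hydrogen left, and the C-3 hydrogen lies in the diene plane) enolises only towards C-7, the peracid epoxidises this electron-rich enol ether on the α face anti to the axial angular methyl, and silyl migration with mild acid gives the equatorial 7α (7R) hydroxy ketone while the electron-poor dienoate and dienone alkenes stay intact.

Step 9
Reactants: 19 (2S,3S)-2,3-dimethyloxirane; 6 vinylmagnesium bromide
Product: 20 (2S,3S)-3-methylpent-4-en-2-ol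
Conditions: CH2=CHMgBr (1.5 equiv), CuI (10 mol%), THF, −30 → 0 °C; then aq. NH4Cl
Reagents that add atoms: none
Why: Copper-catalysed SN2 opening of the C2-symmetric trans-epoxide by the vinyl Grignard reagent inverts the attacked carbon and keeps the other, so either carbon gives the same syn (2S,3S) alcohol as a single isomer.

Step 10
Reactants: 18 (1R,2S,7R,8aR)-7-hydroxy-1,8a-dimethyl-6-oxo-1,2,6,7,8,8a-hexahydronaphthalen-2-yl (2E)-penta-2,4-dienoate; 20 (2S,3S)-3-methylpent-4-en-2-ol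
Product: 21 (1R,2S,7R,8aR)-7-hydroxy-1,8a-dimethyl-6-oxo-1,2,6,7,8,8a-hexahydronaphthalen-2-yl (2E,4E,6S,7S)-7-hydroxy-6-methylocta-2,4-dienoate
Conditions: second-generation Hoveyda–Grubbs catalyst, RuCl2(H2IMes)(=CH-C6H4-2-O-i-Pr) (7 mol%), 20 (4 equiv), CH2Cl2, 40 °C
Reagents that add atoms: none
Why: Olefin cross-metathesis at the terminal alkene of the 2,4-dienoate with excess homoallylic alcohol, driven by loss of ethene, gives the favoured 4E alkene, while the dienone and 2E alkenes are too electron-poor or hindered to react and free hydroxyl groups are tolerated.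

**Compound list**

1 | 2-methylcyclopentane-1,3-dione | CC1C(=O)CCC1=O | starting material
2 | methyl vinyl ketone (but-3-en-2-one) | CC(=O)C=C | starting material
3 | 2-methyl-2-(3-oxobutyl)cyclopentane-1,3-dione | CC(=O)CCC1(C)C(=O)CCC1=O | intermediate
4 | (3aS,7aS)-3a-hydroxy-7a-methylhexahydro-1H-indene-1,5(6H)-dione | C[C@]12CCC(=O)C[C@@]1(O)CCC2=O | intermediate
5 | (S)-7a-methyl-2,3,7,7a-tetrahydro-1H-indene-1,5(6H)-dione (Hajos–Parrish ketone) | C[C@]12CCC(=O)C=C1CCC2=O | intermediate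
6 | vinylmagnesium bromide | C=C[Mg]Br | starting material
7 | bromomagnesium (1R,7aS)-7a-methyl-5-oxo-1-vinyl-2,3,5,6,7,7a-hexahydro-1H-inden-1-olate | C[C@]12CCC(=O)C=C1CC[C@@]2(O[Mg]Br)C=C | intermediate
8 | (1R,7aS)-7a-methyl-1-[(trimethylsilyl)oxy]-1-vinyl-1,2,3,6,7,7a-hexahydro-5H-inden-5-one | C[C@]12CCC(=O)C=C1CC[C@@]2(O[Si](C)(C)C)C=C | intermediate
9 | (4aR,5R)-4a,5-dimethyl-4,4a,7,8-tetrahydronaphthalene-2,6(3H,5H)-dione | O=C1CCC2=CC(=O)CC[C@]2(C)[C@H]1C | intermediate
10 | (4aR,5R,6S)-6-hydroxy-4a,5-dimethyl-4,4a,5,6,7,8-hexahydronaphthalen-2(3H)-one | O[C@H]1CCC2=CC(=O)CC[C@]2(C)[C@H]1C | intermediate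
11 | (2E)-penta-2,4-dienoic acid | C=C/C=C/C(=O)O | starting material
12 | (2E)-penta-2,4-dienoic 2,4,6-trichlorobenzoic anhydride | C=C/C=C/C(=O)OC(=O)c1c(Cl)cc(Cl)cc1Cl | intermediate
13 | (1R,2S,8aR)-1,8a-dimethyl-6-oxo-1,2,3,4,6,7,8,8a-octahydronaphthalen-2-yl (2E)-penta-2,4-dienoate | C=C/C=C/C(=O)O[C@H]1CCC2=CC(=O)CC[C@]2(C)[C@H]1C | intermediate
14 | (1R,2S,8aR)-6-[(tert-butyldimethylsilyl)oxy]-1,8a-dimethyl-1,2,3,7,8,8a-hexahydronaphthalen-2-yl (2E)-penta-2,4-dienoate | C=C/C=C/C(=O)O[C@H]1CC=C2C=C(O[Si](C)(C)C(C)(C)C)CC[C@]2(C)[C@H]1C | intermediate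
15 | (1R,2S,8aR)-1,8a-dimethyl-6-oxo-1,2,6,7,8,8a-hexahydronaphthalen-2-yl (2E)-penta-2,4-dienoate | C=C/C=C/C(=O)O[C@H]1C=CC2=CC(=O)CC[C@]2(C)[C@H]1C | intermediate
16 | (1R,2S,8aR)-1,8a-dimethyl-6-[(trimethylsilyl)oxy]-1,2,8,8a-tetrahydronaphthalen-2-yl (2E)-penta-2,4-dienoate | C=C/C=C/C(=O)O[C@H]1C=CC2=CC(O[Si](C)(C)C)=CC[C@]2(C)[C@H]1C | intermediate
17 | (1R,2S,7R,8aR)-1,8a-dimethyl-6-oxo-7-[(trimethylsilyl)oxy]-1,2,6,7,8,8a-hexahydronaphthalen-2-yl (2E)-penta-2,4-dienoate | C=C/C=C/C(=O)O[C@H]1C=CC2=CC(=O)[C@H](O[Si](C)(C)C)C[C@]2(C)[C@H]1C | intermediate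
18 | (1R,2S,7R,8aR)-7-hydroxy-1,8a-dimethyl-6-oxo-1,2,6,7,8,8a-hexahydronaphthalen-2-yl (2E)-penta-2,4-dienoate | C=C/C=C/C(=O)O[C@H]1C=CC2=CC(=O)[C@H](O)C[C@]2(C)[C@H]1C | intermediate
19 | (2S,3S)-2,3-dimethyloxirane (trans-2,3-epoxybutane) | C[C@@H]1O[C@H]1C | starting material
20 | (2S,3S)-3-methylpent-4-en-2-ol | C[C@H](O)[C@@H](C)C=C | intermediate
21 | (1R,2S,7R,8aR)-7-hydroxy-1,8a-dimethyl-6-oxo-1,2,6,7,8,8a-hexahydronaphthalen-2-yl (2E,4E,6S,7S)-7-hydroxy-6-methylocta-2,4-dienoate | C[C@H](O)[C@@H](C)/C=C/C=C/C(=O)O[C@H]1C=CC2=CC(=O)[C@H](O)C[C@]2(C)[C@H]1C | target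

**Step count and risks**

Total step count: 10. Longest linear sequence: 9 steps (steps 1 to 8, then step 10).

Step 4, the proposed new ring expansion, may give the epoxide or the fluoride in place of the shift, may let the CH2 carbon migrate, or may give a poor ratio at C-4. The fallback uses only known reactions, sets out from 8 and comes back at 9. A peroxide-mediated Wacker oxidation of the vinyl group (PdCl2[2-(4,5-dihydro-1,3-oxazol-2-yl)quinoline], AgSbF6, aq. t-BuOOH, CH2Cl2) gives the methyl ketone (1S,7aS)-1-acetyl-7a-methyl-1-[(trimethylsilyl)oxy]-1,2,3,6,7,7a-hexahydro-5H-inden-5-one F1. BF3·OEt2 in CH2Cl2 at 0 °C takes off the silyl group and brings about the Lewis-acid α-ketol ring enlargement known from the D-homoannulation of 17-hydroxy-20-oxo steroids, in which the quaternary carbon migrates within the chelate, to give the ketol (4aS,5R)-5-hydroxy-4a,5-dimethyl-4,4a,7,8-tetrahydronaphthalene-2,6(3H,5H)-dione F2. SmI2 in THF/MeOH at −78 °C then removes the tertiary hydroxyl, and the samarium enolate is protonated on the axial α face, anti to the angular methyl, to give 9 with the cis-dimethyl arrangement.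

Step 3 may fail through addition to, or enolisation of, the enone. The fallback sets out from 5 and comes back at 8 by masking the enone first. Pyrrolidine (MeOH, 20 °C) converts 5 into the dienamine (7aS)-7a-methyl-5-(pyrrolidin-1-yl)-2,6,7,7a-tetrahydro-1H-inden-1-one F3. CH2=CHMgBr (THF, −78 → 0 °C) adds to the one carbonyl that is left to give the dienamine carbinol (1R,7aS)-7a-methyl-5-(pyrrolidin-1-yl)-1-vinyl-2,6,7,7a-tetrahydro-1H-inden-1-ol F4. Buffered hydrolysis (AcOH, NaOAc, H2O) frees the hydroxy enone (1R,7aS)-1-hydroxy-7a-methyl-1-vinyl-1,2,3,6,7,7a-hexahydro-5H-inden-5-one F5, which is silylated (Me3SiCl, imidazole, DMF) to 8.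

Step 10 may stall because both alkenes are slow metathesis partners. The fallback sets out from 20 and 10 and comes back at 21; it builds the dienoate by olefination and brings it in complete.
- Acid fragment: 20 is silylated (t-BuMe2SiCl, imidazole, DMF) to tert-butyldimethyl{[(2S,3S)-3-methylpent-4-en-2-yl]oxy}silane F6. Ozonolysis (O3, CH2Cl2, −78 °C; PPh3) gives (2R,3S)-3-[(tert-butyldimethylsilyl)oxy]-2-methylbutanal F7. A vinylogous Horner–Wadsworth–Emmons reaction with triethyl 4-phosphonocrotonate (LiN(SiMe3)2, THF, −78 → 0 °C) gives ethyl (2E,4E,6S,7S)-7-[(tert-butyldimethylsilyl)oxy]-6-methylocta-2,4-dienoate F8, and LiOH (THF/H2O) gives (2E,4E,6S,7S)-7-[(tert-butyldimethylsilyl)oxy]-6-methylocta-2,4-dienoic acid F9.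
- Esterification: under the conditions of step 6 the acid is converted into (2E,4E,6S,7S)-7-[(tert-butyldimethylsilyl)oxy]-6-methylocta-2,4-dienoic 2,4,6-trichlorobenzoic anhydride F10 and then, with 10, into (1R,2S,8aR)-1,8a-dimethyl-6-oxo-1,2,3,4,6,7,8,8a-octahydronaphthalen-2-yl (2E,4E,6S,7S)-7-[(tert-butyldimethylsilyl)oxy]-6-methylocta-2,4-dienoate F11.
- Dehydrogenation: the conditions of step 7 give (1R,2S,8aR)-6-[(tert-butyldimethylsilyl)oxy]-1,8a-dimethyl-1,2,3,7,8,8a-hexahydronaphthalen-2-yl (2E,4E,6S,7S)-7-[(tert-butyldimethylsilyl)oxy]-6-methylocta-2,4-dienoate F12 and from it (1R,2S,8aR)-1,8a-dimethyl-6-oxo-1,2,6,7,8,8a-hexahydronaphthalen-2-yl (2E,4E,6S,7S)-7-[(tert-butyldimethylsilyl)oxy]-6-methylocta-2,4-dienoate F13.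
- Hydroxylation and deprotection: the conditions of step 8 give (1R,2S,8aR)-1,8a-dimethyl-6-[(trimethylsilyl)oxy]-1,2,8,8a-tetrahydronaphthalen-2-yl (2E,4E,6S,7S)-7-[(tert-butyldimethylsilyl)oxy]-6-methylocta-2,4-dienoate F14 and then (1R,2S,7R,8aR)-1,8a-dimethyl-6-oxo-7-[(trimethylsilyl)oxy]-1,2,6,7,8,8a-hexahydronaphthalen-2-yl (2E,4E,6S,7S)-7-[(tert-butyldimethylsilyl)oxy]-6-methylocta-2,4-dienoate F15. HF·pyridine (THF, 0 °C) in place of citric acid removes both silyl groups to give 21.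

**Further compounds**

F1 | step 4 | (1S,7aS)-1-acetyl-7a-methyl-1-[(trimethylsilyl)oxy]-1,2,3,6,7,7a-hexahydro-5H-inden-5-one | C[C@]12CCC(=O)C=C1CC[C@@]2(O[Si](C)(C)C)C(C)=O
F2 | step 4 | (4aS,5R)-5-hydroxy-4a,5-dimethyl-4,4a,7,8-tetrahydronaphthalene-2,6(3H,5H)-dione | O=C1CCC2=CC(=O)CC[C@]2(C)[C@@]1(C)O
F3 | step 3 | (7aS)-7a-methyl-5-(pyrrolidin-1-yl)-2,6,7,7a-tetrahydro-1H-inden-1-one | C[C@]12CCC(N3CCCC3)=CC1=CCC2=O
F4 | step 3 | (1R,7aS)-7a-methyl-5-(pyrrolidin-1-yl)-1-vinyl-2,6,7,7a-tetrahydro-1H-inden-1-ol | C[C@]12CCC(N3CCCC3)=CC1=CC[C@@]2(O)C=C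
F5 | step 3 | (1R,7aS)-1-hydroxy-7a-methyl-1-vinyl-1,2,3,6,7,7a-hexahydro-5H-inden-5-one | C[C@]12CCC(=O)C=C1CC[C@@]2(O)C=C
F6 | step 10 | tert-butyldimethyl{[(2S,3S)-3-methylpent-4-en-2-yl]oxy}silane | C[C@H](O[Si](C)(C)C(C)(C)C)[C@@H](C)C=C
F7 | step 10 | (2R,3S)-3-[(tert-butyldimethylsilyl)oxy]-2-methylbutanal | C[C@H](O[Si](C)(C)C(C)(C)C)[C@@H](C)C=O
F8 | step 10 | ethyl (2E,4E,6S,7S)-7-[(tert-butyldimethylsilyl)oxy]-6-methylocta-2,4-dienoate | C[C@H](O[Si](C)(C)C(C)(C)C)[C@@H](C)/C=C/C=C/C(=O)OCC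
F9 | step 10 | (2E,4E,6S,7S)-7-[(tert-butyldimethylsilyl)oxy]-6-methylocta-2,4-dienoic acid | C[C@H](O[Si](C)(C)C(C)(C)C)[C@@H](C)/C=C/C=C/C(=O)O
F10 | step 10 | (2E,4E,6S,7S)-7-[(tert-butyldimethylsilyl)oxy]-6-methylocta-2,4-dienoic 2,4,6-trichlorobenzoic anhydride | C[C@H](O[Si](C)(C)C(C)(C)C)[C@@H](C)/C=C/C=C/C(=O)OC(=O)c1c(Cl)cc(Cl)cc1Cl
F11 | step 10 | (1R,2S,8aR)-1,8a-dimethyl-6-oxo-1,2,3,4,6,7,8,8a-octahydronaphthalen-2-yl (2E,4E,6S,7S)-7-[(tert-butyldimethylsilyl)oxy]-6-methylocta-2,4-dienoate | C[C@H](O[Si](C)(C)C(C)(C)C)[C@@H](C)/C=C/C=C/C(=O)O[C@H]1CCC2=CC(=O)CC[C@]2(C)[C@H]1C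
F12 | step 10 | (1R,2S,8aR)-6-[(tert-butyldimethylsilyl)oxy]-1,8a-dimethyl-1,2,3,7,8,8a-hexahydronaphthalen-2-yl (2E,4E,6S,7S)-7-[(tert-butyldimethylsilyl)oxy]-6-methylocta-2,4-dienoate | C[C@H](O[Si](C)(C)C(C)(C)C)[C@@H](C)/C=C/C=C/C(=O)O[C@H]1CC=C2C=C(O[Si](C)(C)C(C)(C)C)CC[C@]2(C)[C@H]1C
F13 | step 10 | (1R,2S,8aR)-1,8a-dimethyl-6-oxo-1,2,6,7,8,8a-hexahydronaphthalen-2-yl (2E,4E,6S,7S)-7-[(tert-butyldimethylsilyl)oxy]-6-methylocta-2,4-dienoate | C[C@H](O[Si](C)(C)C(C)(C)C)[C@@H](C)/C=C/C=C/C(=O)O[C@H]1C=CC2=CC(=O)CC[C@]2(C)[C@H]1C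
F14 | step 10 | (1R,2S,8aR)-1,8a-dimethyl-6-[(trimethylsilyl)oxy]-1,2,8,8a-tetrahydronaphthalen-2-yl (2E,4E,6S,7S)-7-[(tert-butyldimethylsilyl)oxy]-6-methylocta-2,4-dienoate | C[C@H](O[Si](C)(C)C(C)(C)C)[C@@H](C)/C=C/C=C/C(=O)O[C@H]1C=CC2=CC(O[Si](C)(C)C)=CC[C@]2(C)[C@H]1C
F15 | step 10 | (1R,2S,7R,8aR)-1,8a-dimethyl-6-oxo-7-[(trimethylsilyl)oxy]-1,2,6,7,8,8a-hexahydronaphthalen-2-yl (2E,4E,6S,7S)-7-[(tert-butyldimethylsilyl)oxy]-6-methylocta-2,4-dienoate | C[C@H](O[Si](C)(C)C(C)(C)C)[C@@H](C)/C=C/C=C/C(=O)O[C@H]1C=CC2=CC(=O)[C@H](O[Si](C)(C)C)C[C@]2(C)[C@H]1C
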